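**Retrosynthetic overview**
1. The target comes from its side-chain diol acetonide by ketal hydrolysis (last step).
2. The bicyclic core is made in one flask from a chiral δ-keto α-hydroxy ester, a cis-epoxy aldehyde and Hantzsch ester. Ring order: the cyclohexane-1,3-dione first (Dieckmann, C5–OH carried in from the chiral pool), then the C3–C3a bond (reductive Knoevenagel), then the dihydrofuran (5-exo epoxide opening by the dione enolate oxygen, inversion at C2).
3. The cis-epoxy aldehyde comes from Sharpless epoxidation of a Z-allylic alcohol, itself made by B-alkyl Suzuki coupling of a terminal alkene with (Z)-3-iodobut-2-en-1-ol.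
4. The terminal alkene carrying the unlike sec/tert diol comes from geraniol by Sharpless epoxidation, then Payne rearrangement with sulfonium-ylide homologation.
5. The δ-keto α-hydroxy ester comes from (R)-5-oxotetrahydrofuran-2-carboxylic acid by MeLi addition to the lactone and O-methylation.

Assumption and notation: geraniol, but-2-yn-1-ol and (R)-5-oxotetrahydrofuran-2-carboxylic acid (the D-glutamic-acid-derived lactone acid) are bought; core locants are O1, C2, C3, C3a, C4(=O), C5(OH), C6, C7, C7a; side-chain carbinols are C2′, C5′, C6′; "Diox" = (4R,5S)-2,2,5-trimethyl-5-(4-methylpent-3-en-1-yl)-1,3-dioxolan-4-yl.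

Step 1
Reactants: 1 geraniol
Product: 2 [(2S,3S)-3-methyl-3-(4-methylpent-3-en-1-yl)oxiran-2-yl]methanol
Conditions: Ti(OiPr)4 (5 mol %), L-(+)-DET (6 mol %), t-BuOOH, 4 Å MS, CH2Cl2, −20 °C
Reagents that add atoms: tert-butyl hydroperoxide, CC(C)(C)OO
Why: Katsuki–Sharpless asymmetric epoxidation: the titanium tartrate binds the allylic OH, so only the 2,3-alkene reacts, and L-(+)-DET gives the (2S,3S) trans-epoxide.

Step 2
Reactants: 2 [(2S,3S)-3-methyl-3-(4-methylpent-3-en-1-yl)oxiran-2-yl]methanol
Product: 4 (3R,4S)-4,8-dimethylnona-1,7-diene-3,4-diol, via terminal epoxide 3 (not isolated)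
Conditions: Me3S+ I− (4 equiv), n-BuLi (4 equiv), THF, −10 → 23 °C
Reagents that add atoms: trimethylsulfonium iodide, C[S+](C)C.[I-]
Why: Payne rearrangement (C1–O− attacks C2 with inversion, the tertiary centre is untouched) gives terminal epoxide 3, which dimethylsulfonium methylide opens at CH2 and which then loses Me2S (Corey–Chaykovsky-type one-carbon homologation to an allylic alcohol), so the inversion converts the trans-epoxide into the unlike diol needed at C5′ (R) and C6′ (S).

Step 3
Reactants: 4 (3R,4S)-4,8-dimethylnona-1,7-diene-3,4-diol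
Product: 5 (4R,5S)-4-ethenyl-2,2,5-trimethyl-5-(4-methylpent-3-en-1-yl)-1,3-dioxolane
Conditions: Me2C(OMe)2, PPTS (cat.), CH2Cl2, 23 °C
Reagents that add atoms: 2,2-dimethoxypropane, COC(C)(C)OC
Why: Acid-catalysed transketalisation masks the vicinal sec/tert diol for the borane, titanium, oxidant and base steps that follow and touches no stereocentre.

Step 4
Reactants: 6 but-2-yn-1-ol
Product: 8 (Z)-3-iodobut-2-en-1-ol, via cyclic vinylalanate 7 (not isolated)
Conditions: Red-Al, THF, 0 → 23 °C; then I2, THF, −78 → 0 °C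
Reagents that add atoms: iodine, II
Why: Hydroxyl-directed trans-hydroalumination places aluminium on C3 in a five-membered alkoxy-alanate, and iodinolysis with retention gives only the Z vinyl iodide.

Step 5
Reactants: 5 (4R,5S)-4-ethenyl-2,2,5-trimethyl-5-(4-methylpent-3-en-1-yl)-1,3-dioxolane; 8 (Z)-3-iodobut-2-en-1-ol
Product: 10 (2Z)-3-methyl-5-Diox-pent-2-en-1-ol, via B-alkyl-9-BBN adduct 9 (not isolated)
Conditions: 9-BBN, THF, 0 → 23 °C; then 8, Pd(dppf)Cl2 (5 mol %), AsPh3, Cs2CO3, DMF–H2O, 23 °C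
Reagents that add atoms: none
Why: 9-BBN hydroborates only the monosubstituted alkene (anti-Markovnikov), and B-alkyl Suzuki–Miyaura coupling retains the vinyl iodide geometry, fixing the Z trisubstituted alkene.

Step 6
Reactants: 10 (2Z)-3-methyl-5-Diox-pent-2-en-1-ol
Product: 11 [(2R,3S)-3-methyl-3-(2-Diox-ethyl)oxiran-2-yl]methanol
Conditions: Ti(OiPr)4 (1.0 equiv), D-(−)-DET (1.2 equiv), t-BuOOH, 4 Å MS, CH2Cl2, −20 °C
Reagents that add atoms: tert-butyl hydroperoxide, CC(C)(C)OO
Why: Katsuki–Sharpless asymmetric epoxidation reaches only the alkene next to the free allylic OH, and D-(−)-DET on a Z (nerol-type) allylic alcohol gives the (2R,3S) cis-epoxide, which sets C2′ (S) directly and sets up C2 for inversion in step 9.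

Step 7
Reactants: 11 [(2R,3S)-3-methyl-3-(2-Diox-ethyl)oxiran-2-yl]methanol
Product: 12 (2S,3S)-3-methyl-3-(2-Diox-ethyl)oxirane-2-carbaldehyde
Conditions: Dess–Martin periodinane, NaHCO3, CH2Cl2, 0 → 23 °C
Reagents that add atoms: none
Why: Buffered Dess–Martin oxidation of the primary epoxy alcohol does not epimerise the epoxide (the CIP label of the epoxide CH changes from R to S with no change in geometry).

Step 8
Reactants: 13 (2R)-5-oxooxolane-2-carboxylic acid
Product: 15 methyl (2R)-2-hydroxy-5-oxohexanoate, via lithium hydroxy keto carboxylate 14 (not isolated)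
Conditions: MeLi (2.05 equiv), THF, −78 °C; AcOH (1.0 equiv); then MeI, DMF, 23 °C
Reagents that add atoms: methyllithium, [Li]C; iodomethane, CI
Why: At −78 °C MeLi first forms the unreactive lithium carboxylate and then adds once to the lactone carbonyl (stable tetrahedral lactolate), so protonation releases the methyl ketone and the free hydroxyl with the stereocentre untouched, and SN2 O-methylation of the carboxylate gives the ester.

Step 9
Reactants: 15 methyl (2R)-2-hydroxy-5-oxohexanoate; 12 (2S,3S)-3-methyl-3-(2-Diox-ethyl)oxirane-2-carbaldehyde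
Product: 19 (2S,5R)-5-hydroxy-2-[(2S)-2-hydroxy-4-Diox-butan-2-yl]-2,3,6,7-tetrahydro-1-benzofuran-4(5H)-one, via hydroxy dione 16 (not isolated), via alkylidene dione 17 (not isolated), via epoxyalkyl dione 18 (not isolated)
Conditions: 15 (1.3 equiv), KOtBu (2.6 equiv), THF, 0 → 45 °C; AcOH (2.6 equiv); then 12, Hantzsch ester (1.2 equiv), L-proline (20 mol %), CH2Cl2, 23 °C; then KOtBu (3 equiv), 0 °C; AcOH quench
Reagents that add atoms: none
Why: Proposed new method: KOtBu turns 15 into its alkoxide/methyl-ketone enolate, which closes the six-membered ring by Dieckmann condensation to dione 16 without risk to C5 (neither the α-oxido ester nor the dione enolate can enolise there); proline-catalysed Knoevenagel condensation of 16 with 12 gives 17, Hantzsch-ester hydride transfer gives 18, and the K+-bridged C5-alkoxide/enolate dianion then opens the epoxide 5-exo-tet at the secondary carbon through the distal enolate oxygen (the oxygen next to C5 is held in the five-membered potassium chelate and is electrostatically deactivated by the neighbouring alkoxide), with inversion that sets C2 (S) and leaves the epoxide oxygen as the C2′ (S) tertiary alcohol; the closest known reaction types are the Dieckmann synthesis of cyclohexane-1,3-diones from δ-keto esters, the amino-acid/Hantzsch-ester three-component reductive alkylation of 1,3-diones, and the base-mediated cyclisation of 2-(2,3-epoxyalkyl)-1,3-diones to 2-(1-hydroxyalkyl)dihydrofurans.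

Step 10
Reactants: 19 (2S,5R)-5-hydroxy-2-[(2S)-2-hydroxy-4-Diox-butan-2-yl]-2,3,6,7-tetrahydro-1-benzofuran-4(5H)-one
Product: 20 (2S,5R)-5-hydroxy-2-[(2S,5R,6S)-2,5,6-trihydroxy-6,10-dimethylundec-9-en-2-yl]-2,3,6,7-tetrahydro-1-benzofuran-4(5H)-one
Conditions: AcOH–H2O (4:1), 40 °C
Reagents that add atoms: none
Why: Mild acid-catalysed hydrolysis of the isopropylidene ketal frees the C5′/C6′ diol; the vinylogous ester, the tertiary alcohols and the trisubstituted alkene tolerate aqueous acetic acid and no stereocentre is involved.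

**Compound list**
1 | geraniol | CC(C)=CCC/C(C)=C/CO | starting material
2 | [(2S,3S)-3-methyl-3-(4-methylpent-3-en-1-yl)oxiran-2-yl]methanol | CC(C)=CCC[C@]1(C)O[C@H]1CO | intermediate
3 | (2S)-6-methyl-2-[(2R)-oxiran-2-yl]hept-5-en-2-ol (terminal epoxide, in flask) | CC(C)=CCC[C@](C)(O)[C@H]1CO1 | intermediate
4 | (3R,4S)-4,8-dimethylnona-1,7-diene-3,4-diol | CC(C)=CCC[C@](C)(O)[C@H](O)C=C | intermediate
5 | (4R,5S)-4-ethenyl-2,2,5-trimethyl-5-(4-methylpent-3-en-1-yl)-1,3-dioxolane | CC(C)=CCC[C@]1(C)OC(C)(C)O[C@@H]1C=C | intermediate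
6 | but-2-yn-1-ol | CC#CCO | starting material
7 | sodium 2,2-bis(2-methoxyethoxy)-3-methyl-2,5-dihydro-1,2-oxaaluminol-2-uide (cyclic vinylalanate, in flask) | CC1=CCO[Al-]1(OCCOC)OCCOC.[Na+] | intermediate
8 | (Z)-3-iodobut-2-en-1-ol | C/C(I)=C/CO | intermediate
9 | 9-(2-Diox-ethyl)-9-borabicyclo[3.3.1]nonane (in flask) | CC(C)=CCC[C@]1(C)OC(C)(C)O[C@@H]1CCB1C2CCCC1CCC2 | intermediate
10 | (2Z)-3-methyl-5-Diox-pent-2-en-1-ol | CC(C)=CCC[C@]1(C)OC(C)(C)O[C@@H]1CC/C(C)=C\CO | intermediate
11 | [(2R,3S)-3-methyl-3-(2-Diox-ethyl)oxiran-2-yl]methanol | CC(C)=CCC[C@]1(C)OC(C)(C)O[C@@H]1CC[C@]2(C)O[C@@H]2CO | intermediate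
12 | (2S,3S)-3-methyl-3-(2-Diox-ethyl)oxirane-2-carbaldehyde | CC(C)=CCC[C@]1(C)OC(C)(C)O[C@@H]1CC[C@]2(C)O[C@@H]2C=O | intermediate
13 | (2R)-5-oxooxolane-2-carboxylic acid | OC(=O)[C@H]1CCC(=O)O1 | starting material
14 | lithium (2R)-2-hydroxy-5-oxohexanoate (in flask) | CC(=O)CC[C@@H](O)C([O-])=O.[Li+] | intermediate
15 | methyl (2R)-2-hydroxy-5-oxohexanoate | CC(=O)CC[C@@H](O)C(=O)OC | intermediate
16 | (4R)-4-hydroxycyclohexane-1,3-dione (in flask) | O=C1CC(=O)[C@H](O)CC1 | intermediate
17 | (4R)-4-hydroxy-2-{[(2R,3S)-3-methyl-3-(2-Diox-ethyl)oxiran-2-yl]methylidene}cyclohexane-1,3-dione (in flask) | CC(C)=CCC[C@]1(C)OC(C)(C)O[C@@H]1CC[C@]2(C)O[C@@H]2C=C3C(=O)CC[C@@H](O)C3=O | intermediate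
18 | (6R)-3,6-dihydroxy-2-{[(2R,3S)-3-methyl-3-(2-Diox-ethyl)oxiran-2-yl]methyl}cyclohex-2-en-1-one (in flask) | CC(C)=CCC[C@]1(C)OC(C)(C)O[C@@H]1CC[C@]2(C)O[C@@H]2CC3=C(O)CC[C@@H](O)C3=O | intermediate
19 | (2S,5R)-5-hydroxy-2-[(2S)-2-hydroxy-4-Diox-butan-2-yl]-2,3,6,7-tetrahydro-1-benzofuran-4(5H)-one | CC(C)=CCC[C@]1(C)OC(C)(C)O[C@@H]1CC[C@](C)(O)[C@@H]2CC3=C(CC[C@@H](O)C3=O)O2 | intermediate
20 | (2S,5R)-5-hydroxy-2-[(2S,5R,6S)-2,5,6-trihydroxy-6,10-dimethylundec-9-en-2-yl]-2,3,6,7-tetrahydro-1-benzofuran-4(5H)-one | CC(C)=CCC[C@](C)(O)[C@H](O)CC[C@](C)(O)[C@@H]1CC2=C(CC[C@@H](O)C2=O)O1 | target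

**Step count and risks**
Total step count: 10. Longest linear sequence: 8 (steps 1, 2, 3, 5, 6, 7, 9, 10).

Most likely to fail, first: step 9. The Dieckmann closure has to work on an α-oxido ester, and the hydroxylated dione could close through the wrong enolate oxygen to give the regioisomeric vinylogous ester. The fallback sets out from 12 and returns at 19. The same one-flask sequence is run with commercial methyl 5-oxohexanoate in place of 15. Dieckmann closure gives cyclohexane-1,3-dione F1 in the flask. Reductive alkylation with 12 gives 2-{[(2R,3S)-3-methyl-3-(2-Diox-ethyl)oxiran-2-yl]methylidene}cyclohexane-1,3-dione F2 and then 3-hydroxy-2-{[(2R,3S)-3-methyl-3-(2-Diox-ethyl)oxiran-2-yl]methyl}cyclohex-2-en-1-one F3. Base closes this symmetric dione, where no oxygen choice exists, to (2S)-2-[(2S)-2-hydroxy-4-Diox-butan-2-yl]-2,3,6,7-tetrahydro-1-benzofuran-4(5H)-one F4, so both rings still form together. The C5 hydroxyl is then put in by kinetic α′-deprotonation (LDA, 2.2 equiv, THF, −78 °C) and oxidation with the enantiomer of Davis (camphorsulfonyl)oxaziridine that gives 5R, which returns the route at 19. Reagent control here is only moderate, so the minor C5 epimer would have to be removed by chromatography.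

Second: step 2. The Payne equilibrium of a 3,3-disubstituted epoxy alcohol and the ylide trapping may be slow or incomplete. The fallback sets out from 1 and returns at 3, now as an isolated compound that is carried to 4 with the same ylide. Sharpless epoxidation with D-(−)-DET gives [(2R,3R)-3-methyl-3-(4-methylpent-3-en-1-yl)oxiran-2-yl]methanol F5. Acid-catalysed hydrolysis (cat. HClO4, THF–H2O, 0 °C) opens the tertiary carbon with inversion to (2R,3S)-3,7-dimethyloct-6-ene-1,2,3-triol F6. Selective primary tosylation (TsCl, pyridine, −20 °C) gives (2R,3S)-2,3-dihydroxy-3,7-dimethyloct-6-en-1-yl 4-methylbenzenesulfonate F7, and K2CO3 in MeOH closes it to 3. This reaches the same unlike diol by inverting the tertiary instead of the secondary carbon.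

Third: step 8. MeLi may over-add, or the one-pot carboxylate methylation may be sluggish. The fallback sets out from 13 and returns at 16 inside the key-step flask. (COCl)2 with cat. DMF gives (2R)-5-oxooxolane-2-carbonyl chloride F8, and Me2CuLi (THF, −78 °C) acylates chemoselectively to (5R)-5-acetyloxolan-2-one F9. In the first stage of step 9, LiHMDS (2.2 equiv, −78 → 0 °C) forms the kinetic methyl enolate, which attacks the lactone carbonyl and expels the C5 oxygen (intramolecular Claisen, O-to-C acyl transfer), giving 16 as its dianion. The rest of step 9 is unchanged. The risk in this variant is enolisation toward C5, which would erode the stereocentre.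

Further compounds
F1 | step 9 | cyclohexane-1,3-dione | O=C1CCCC(=O)C1
F2 | step 9 | 2-{[(2R,3S)-3-methyl-3-(2-Diox-ethyl)oxiran-2-yl]methylidene}cyclohexane-1,3-dione | CC(C)=CCC[C@]1(C)OC(C)(C)O[C@@H]1CC[C@]2(C)O[C@@H]2C=C3C(=O)CCCC3=O
F3 | step 9 | 3-hydroxy-2-{[(2R,3S)-3-methyl-3-(2-Diox-ethyl)oxiran-2-yl]methyl}cyclohex-2-en-1-one | CC(C)=CCC[C@]1(C)OC(C)(C)O[C@@H]1CC[C@]2(C)O[C@@H]2CC3=C(O)CCCC3=O
F4 | step 9 | (2S)-2-[(2S)-2-hydroxy-4-Diox-butan-2-yl]-2,3,6,7-tetrahydro-1-benzofuran-4(5H)-one | CC(C)=CCC[C@]1(C)OC(C)(C)O[C@@H]1CC[C@](C)(O)[C@@H]2CC3=C(CCCC3=O)O2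
F5 | step 2 | [(2R,3R)-3-methyl-3-(4-methylpent-3-en-1-yl)oxiran-2-yl]methanol | CC(C)=CCC[C@@]1(C)O[C@@H]1CO
F6 | step 2 | (2R,3S)-3,7-dimethyloct-6-ene-1,2,3-triol | CC(C)=CCC[C@](C)(O)[C@H](O)CO
F7 | step 2 | (2R,3S)-2,3-dihydroxy-3,7-dimethyloct-6-en-1-yl 4-methylbenzenesulfonate | CC(C)=CCC[C@](C)(O)[C@H](O)COS(=O)(=O)c1ccc(C)cc1
F8 | step 8 | (2R)-5-oxooxolane-2-carbonyl chloride | ClC(=O)[C@H]1CCC(=O)O1
F9 | step 8 | (5R)-5-acetyloxolan-2-one | CC(=O)[C@H]1CCC(=O)O1
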